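A chemist holding readings of Q and J sees converted Q missing from them, and wants to know whether the flask's unread Q sits in D and Z.

| flask | Q | G | remark | time |
|---|---|---|---|---|
| birch | 0.70 mM | 0.50 mM | run made earlier |  |
| cedar | 1.1 mM | 0.50 mM | run made earlier |  |
| flask | 0.50 mM | 0.500 mM |  | 5.0 min |

| run | time / min | Q / % | J / % |
|---|---|---|---|
| birch | 0.333 | 75.8 | 7.5 |
| birch | 0.500 | 66.7 | 10.2 |
| birch | 0.833 | 54.7 | 12.5 |
| birch | 1.33 | 41.5 | 15.9 |
| birch | 2.50 | 29.4 | 21.7 |
| birch | 4.00 | 18.1 | 24.0 |
| cedar | 0.667 | 62.0 | 8.7 |
| cedar | 1.33 | 46.6 | 11.9 |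
| cedar | 2.00 | 39.2 | 12.5 |
| cedar | 2.50 | 36.4 | 10.6 |
| cedar | 3.00 | 32.0 | 10.5 |
| cedar | 4.00 | 27.7 | 10.6 |

(standard deviation of a reading: 1 percentage point)

- Q at 5.0 min, in percent of the Q charged
- J at 5.0 min, in percent of the Q charged
- D at 5.0 min, in percent of the Q charged
- Z at 5.0 min, in percent of the Q charged

- the numbers in the tables scatter by 1 percentage point (one standard deviation)
- a reading or a percentage of J counts all its forms, free or not

I turned the question round: what would the readings have to show for D and Z to hold that unread Q? Taking each adduct to keep the G it took, each Q in D carries 2 G and each in Z carries 3. So the G charged, less the G in J, divided by the Q neither read as Q nor as J, would have to reach 2. At birch's last reading this ratio was 0.819, and I called this stoichiometric limit the G ceiling; cedar's last reading gives 0.565, and both stand lower than 2.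

For the flask I replaced birch's bending Q curve by its mean first-order constant, 0.427 min⁻¹, which gave my estimate of Q, 11.8%. Birch's last share of lost Q as J, 29.3%, gave my estimate of J, 25.8%, so I estimated the flask's ceiling at 1.19. Birch's readings over its last stretch gave a lower constant, 0.323 min⁻¹; carrying its last reading on at that constant, as a check on the mean, gave an estimate of 13.1% for Q and 1.21 for the ceiling. I therefore expected an unread product with less G per Q than D.

The forecast, which parts from me on D and Z, gave Q 8%, J 27%, D 40% and Z 25%, holding that “G must turn over, acting catalytically”.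

The flask gave Q 9.29%, J 33.3%, D 0.720% and Z 0.693%, with X at 56.0%, each X counting as two.

    E ⇌ J, rate k1*(cs1 - [J]) while solid is left; crystals form when [J] > cs1 (solubility = 0.00600 mM, k = 0.149 s⁻¹)
    Q + G → J (k = 21.4 M⁻¹ s⁻¹)
    G + J → D (k = 8.76 M⁻¹ s⁻¹)
    Q + J → X (k = 255 M⁻¹ s⁻¹)
    G + D → Z (k = 16.3 M⁻¹ s⁻¹)

The flask's ceiling from these values is 1.16, beside birch's 0.819. A neighbouring flask, the same but charged with 1.2 mM of G, gave Q 0.201% and J 49.9%, so its ceiling is 3.81, above 3. There the count forbids neither D nor Z, yet that flask held D 0.743%, Z 4.62% and X 44.6%.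

The numbers in the tables were computed on assumed constants; noise was put on by code.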